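Numbering used throughout: C1 ketone, C2=C3 furanone alkene (C3 bears the ring oxygen), C4 the CH carrying C15H2OH, C5 CH2, C6 lactone O–CH, C7 fusion CH, C8 angelate CH, C9 CH2, C10 the methyl-bearing O–C, C11–C13 the methylene lactone.

## Analysis of the target

The target 39 is a ten-membered carbocycle (C1–C10) in which an oxygen atom joins C3 to C10. O, C3, C2, C1 and C10 thus form a 3(2H)-furanone, the other ring atoms form a nine-membered oxacycle, and an α-methylene-γ-lactone is fused at C6–C7. It has five stereocentres: C4 (S), C6 (R), C7 (S), C8 (R) and the quaternary C10 (S). H6 and H7 are anti, so the lactone is trans-fused. The C7–C11 bond and the C8 oxygen lie on the same face of the ring. C10 is 1,3 to C8, and C4 lies across the ring next to the furanone.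

The labile functions are the methylene lactone (a Michael acceptor), the (Z)-configured angelate (it isomerises to the tiglate under nucleophilic catalysis), and C4–H, which is vinylogously α to the C1 ketone and has the C15 oxygen in the β position. A free C8 hydroxyl can also take over the lactone carbonyl. The synthesis is hard because a bridged medium ring must be closed, three contiguous ring stereocentres must be set, and three labile functions can only come late.

The strategy rests on one feature. Without the lactone C–O bond, C6 is a plain ring CH2 that lies γ to the C12 carboxyl (C12–C11–C7–C6). The only other γ carbon, C8, carries an acyloxy group and is deactivated towards an electrophilic hydrogen abstractor. A C12 acid can therefore direct an oxidant to C6.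

## Retrosynthetic reasoning

**Endgame (39 back to 33).** No skeletal bond is cut. The C15 hydroxyl of 39 is traced to the carbonate 38. The C11=C13 double bond of 38 is traced to the C13 carbonate 37, which undergoes β-elimination in the forward direction. The O8 ester of 37 is traced to alcohol 34 and angelic acid 35, and 34 to its chloroacetate 33. These functions come last because neither the methylene nor the angelate would survive an oxidation at C6. What is gained is that 33 has no alkene other than the furanone.

**Key cut (33 back to 32).** The O–C6 bond of the lactone is removed, which leaves acid 32 with a bare C5–C6 ethylene bridge. This removes one ring and the C6 stereocentre from everything before it. The forward reaction must pick C6 over C8 and must replace the hydrogen that gives the trans-fused ring.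

**Functional-group adjustment (32 back to 27).** The acid 32 is kept as tert-butyl ester 31 until the last moment, so that a free C12 carboxyl never meets a free C8 hydroxyl, which would close the unwanted 8,12-lactone. Chloroacetate 31 comes from alcohol 30, 30 from silyl ether 29, the two carbonates of 29 from diol 28, and the C13 alcohol of 28 from the malonic half acid 27. One acyl group serves both O13 (later leaving group) and O15 (protecting group), which saves a differentiation.

**C5–C6 (27 back to 25).** Both carbons are unfunctionalised in 32, so this is where a ring-closing alkene leaves no trace. Alkene 26 comes from diene 25 by metathesis. The forward hydrogenation also frees O15 and one malonate carboxyl, so the benzyl groups of 25 are chosen with this step in mind.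

**Furanone (25 back to 14 and 21).** The O–C3 bond is cut to diketone 23 (cyclodehydration forward) and the C2–C3 bond to aldol 22, made from methyl ketone 14 and aldehyde 21. This is the most convergent cut. It separates a C3–C5/C15 piece holding C4 from a C6–C10 piece holding C7, C8 and C10.

**C7–C11 (14 back to 12 and 13).** The malonate carbon is detached from C7, giving the linear allylic carbonate 12 and malonate 13. A branched-selective allylic alkylation creates the C7 stereocentre and the C6 vinyl group needed for ring closure in one step. The two different esters of 13 allow the carboxyls to be told apart later. Carbonate 12 comes from alcohol 11, ether 10 and allylic alcohol 9 by protecting-group changes.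

**C7–C8 and C9–C10 (9 back to 5, 6, 3 and 1).** The C7–C8 bond is cut to aldehyde 5 and alkyne 6. The catalytic alkenylation sets C8 by the ligand alone, independent of the remote quaternary C10. Aldehyde 5 comes from thioester 4. The C9–C10 bond of 4 is an aldol bond between silyl ketene acetal 2 (from 1) and dione 3, which delivers C10, its methyl group and the C1–C2 acetyl unit in one catalytic step.

**C4–C15 (21 back to 15 and 16).** Aldehyde 21 comes from alcohol 20 and imide 19. The C4–C15 bond of 19 is made by auxiliary-controlled alkylation of imide 18, prepared from acid 15 and auxiliary 16. C4 is set here because it becomes epimerisable once it is next to the furanone.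

## Alternatives that were turned down

**Alternative 1: ring expansion by anionic oxy-Cope rearrangement.**
- Disconnection: C3–C4 of the ten-membered ring, with a temporary C1–C6 bond restored, so the medium ring descends from a six-membered ring.
- Forward key step: KN(SiMe3)2 with 18-crown-6 triggers the alkoxide-accelerated [3,3] shift and gives the (E)-cyclodec-5-enone A1.
- For it: the ring forms in a stereospecific pericyclic step with defined alkene geometry. On ring construction it is stronger than the metathesis used here.
- Against it: A1 is far from the target in oxidation pattern. The C3 silyl group must become the furanone oxygen function. The C5=C6 alkene must be turned into a C6 oxygen with C5 reduced, and nothing biases C6 over C5. The C7 arm has only C11 and C12, so C13 needs a late strong-base methylenation. C4–C8 stereochemistry must then be handled on a flexible medium ring.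
- Comparison: the chosen route closes the ring less securely, but sets C4, C7, C8 and C10 in open-chain precursors and needs one oxidation after ring closure.

**Alternative 2: ring closure at C5–C6 by an allylchromium.**
- Disconnection: C5–C6, as in the chosen route, but at the aldehyde oxidation level.
- Forward key step: CrCl2 converts an allylic bromide on the furanone into an allylchromium that adds to a C6 aldehyde in the same molecule. This gives the ten-membered C6 alcohol A2 with a C4 exo-methylene.
- For it: the ring and the C6 oxygen arrive together by a chemoselective carbonyl addition, and the angelate is already in place. It is shorter and places the C6 oxygen more securely than a C–H oxidation.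
- Against it: the C6 configuration is set during macrocyclisation under conformational control. More seriously, the C4 exo-methylene of A2 must become CH–CH2OH of defined configuration. That is an anti-Markovnikov hydration of an electron-poor cross-conjugated alkene in the presence of the angelate and the lactone precursor.
- Comparison: the chosen route fixes C4 by an auxiliary before the furanone exists and never has to tell alkenes apart late.

**Alternative 3: tethered vinyl-radical cyclisation with oxygen capture.**
- Disconnection: C7–C11 and C8–O.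
- Forward key step: Bu3SnH with excess TEMPO turns a bromoacetal on O6 into a vinyl radical that adds to C7 of a ring alkene. The C8 radical is trapped by the nitroxide to give the methylene acetal A3.
- For it: the methylene is never masked, and the C8 oxygen comes with the C–C bond. On that point it is more direct than the present plan.
- Against it: it needs the bridged bicycle with the C6 oxygen already set, so the ring problem and the C6 stereocentre are only moved. The ring fusion from a 5-exo closure on a medium-ring alkene and the face of trapping at C8 depend on ring conformation. The tin hydride and the nitroxide also compete for the vinyl radical and for each other. N–O cleavage, acylation and acetal oxidation follow on a compound that already carries the methylene.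
- Comparison: the chosen route creates only C6 on the ring, with the other centres set by catalysts or an auxiliary.

Key step: step 23

Assumption: C11 is formed in step 8 as a mixture of both configurations and is carried unassigned (no descriptor in names or SMILES) until step 26 makes it trigonal. Descriptors given for compounds 22–39 use the C1–C15 numbering above.

## Route

Step 1
Reactants: 1 S-ethyl ethanethioate
Product: 2 1-(ethylsulfanyl)-1-[(trimethylsilyl)oxy]ethene
Conditions: LDA, THF, −78 °C; Me3SiCl
Reagents that add atoms: chlorotrimethylsilane, C[Si](C)(C)Cl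
Why: Kinetic enolisation of the thioester and O-silylation should give the silyl ketene thioacetal, the nucleophile class suited to the copper–bis(oxazoline) Mukaiyama aldol addition of step 2.

Step 2
Reactants: 2 1-(ethylsulfanyl)-1-[(trimethylsilyl)oxy]ethene; 3 butane-2,3-dione
Product: 4 S-ethyl (3S)-3-methyl-4-oxo-3-[(trimethylsilyl)oxy]pentanethioate
Conditions: Cu(OTf)2, (S,S)-t-Bu-box (10 mol %), THF, −78 °C; dione in excess, non-acidic work-up
Reagents that add atoms: none
Why: Catalytic enantioselective Mukaiyama aldol addition to a 1,2-dicarbonyl compound that chelates divalent copper in the C2-symmetric bis(oxazoline) complex; one tert-butyl group shields a face of the bound ketone, so the catalyst sets C10, the (S,S) ligand being chosen by analogy with the sense known for pyruvate esters. Silyl transfer to the aldolate turns the catalyst over and leaves the tertiary oxygen protected.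

Step 3
Reactants: 4 S-ethyl (3S)-3-methyl-4-oxo-3-[(trimethylsilyl)oxy]pentanethioate
Product: 5 (3S)-3-methyl-4-oxo-3-[(trimethylsilyl)oxy]pentanal
Conditions: Et3SiH, Pd/C (10%), acetone, rt; used crude
Reagents that add atoms: none
Why: Fukuyama reduction: palladium inserts into the C–S bond and the silane delivers hydride, so the thioester should become the aldehyde while ketone and silyl ether stay. The β-silyloxy aldehyde is not chromatographed, to avoid β-elimination.

Step 4
Reactants: 5 (3S)-3-methyl-4-oxo-3-[(trimethylsilyl)oxy]pentanal; 6 1-methoxy-4-[(prop-2-yn-1-yloxy)methyl]benzene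
Product: 9 (3S,5R,6E)-5-hydroxy-8-[(4-methoxybenzyl)oxy]-3-methyl-3-[(trimethylsilyl)oxy]oct-6-en-2-one, via the (E)-alkenyl(dicyclohexyl)borane 7 (not isolated), via the (E)-alkenyl(methyl)zinc 8 (not isolated)
Conditions: 6, Cy2BH, toluene, 0 °C to rt; Me2Zn, −78 °C; (−)-MIB (10 mol %); 5, −30 to 0 °C; aq NH4Cl
Reagents that add atoms: none
Why: Syn hydroboration fixes the (E)-geometry, boron-to-zinc exchange gives an alkenylzinc that adds to the aldehyde but not the ketone, and the amino alcohol catalyst (Oppolzer-type asymmetric alkenylation) directs attack to the Si face, which is the (R) configuration at C8. The non-chelating silyl ether on C10 leaves control with the ligand.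

Step 5
Reactants: 9 (3S,5R,6E)-5-hydroxy-8-[(4-methoxybenzyl)oxy]-3-methyl-3-[(trimethylsilyl)oxy]oct-6-en-2-one
Product: 10 (3S,5R,6E)-5-[(tert-butyldimethylsilyl)oxy]-8-[(4-methoxybenzyl)oxy]-3-methyl-3-[(trimethylsilyl)oxy]oct-6-en-2-one
Conditions: t-BuMe2SiCl, imidazole, DMF, rt
Reagents that add atoms: tert-butyldimethylsilyl chloride, CC(C)(C)[Si](C)(C)Cl
Why: Standard silylation of the secondary allylic alcohol; the ether must keep O8 from attacking the iridium allyl in step 8 and from lactonising until step 20.

Step 6
Reactants: 10 (3S,5R,6E)-5-[(tert-butyldimethylsilyl)oxy]-8-[(4-methoxybenzyl)oxy]-3-methyl-3-[(trimethylsilyl)oxy]oct-6-en-2-one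
Product: 11 (3S,5R,6E)-5-[(tert-butyldimethylsilyl)oxy]-8-hydroxy-3-methyl-3-[(trimethylsilyl)oxy]oct-6-en-2-one
Conditions: DDQ, CH2Cl2/pH 7 buffer, 0 °C
Reagents that add atoms: none
Why: Oxidative cleavage of the p-methoxybenzyl ether by hydride abstraction is orthogonal to both silyl ethers and the ketone; the buffer protects the tertiary trimethylsilyl ether.

Step 7
Reactants: 11 (3S,5R,6E)-5-[(tert-butyldimethylsilyl)oxy]-8-hydroxy-3-methyl-3-[(trimethylsilyl)oxy]oct-6-en-2-one
Product: 12 (2E,4R,6S)-4-[(tert-butyldimethylsilyl)oxy]-6-methyl-7-oxo-6-[(trimethylsilyl)oxy]oct-2-en-1-yl methyl carbonate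
Conditions: ClCO2Me, pyridine, CH2Cl2, 0 °C
Reagents that add atoms: methyl chloroformate, COC(=O)Cl
Why: Acylation to the linear allylic methyl carbonate, the usual leaving group for iridium-catalysed allylic substitution because the methoxide it releases acts as the base.

Step 8
Reactants: 12 (2E,4R,6S)-4-[(tert-butyldimethylsilyl)oxy]-6-methyl-7-oxo-6-[(trimethylsilyl)oxy]oct-2-en-1-yl methyl carbonate; 13 benzyl tert-butyl propanedioate
Product: 14 1-benzyl 3-tert-butyl 2-{(3R,4R,6S)-4-[(tert-butyldimethylsilyl)oxy]-6-methyl-7-oxo-6-[(trimethylsilyl)oxy]oct-1-en-3-yl}propanedioate (C11 epimers)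
Conditions: [Ir(cod)Cl]2 (2 mol %), (Sa,S,S)-binaphthyl bis(1-phenylethyl)phosphoramidite (4 mol %), TBD (8 mol %), THF, rt to 50 °C
Reagents that add atoms: none
Why: Iridium-catalysed asymmetric allylic alkylation: the cyclometallated iridium phosphoramidite ionises the carbonate to a π-allyl complex that a malonate attacks at the substituted terminus, giving the branched product with a terminal vinyl group. The ligand sets C7; the (Sa,S,S) antipode is chosen by the usual facial model so that the malonate carbon ends anti to the C8 oxygen in the zigzag projection. The mixed malonate lets the two carboxyls be distinguished later.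

Step 9
Reactants: 15 but-3-enoic acid; 16 (4R)-4-benzyl-1,3-oxazolidin-2-one
Product: 18 (4R)-4-benzyl-3-(but-3-enoyl)-1,3-oxazolidin-2-one, via but-3-enoic pivalic anhydride 17 (not isolated)
Conditions: t-BuCOCl, Et3N, THF, −20 °C; then 16, LiCl, −20 °C to rt
Reagents that add atoms: none
Why: Mixed-anhydride N-acylation under weakly basic conditions avoids the strong base that would move the alkene into conjugation.

Step 10
Reactants: 18 (4R)-4-benzyl-3-(but-3-enoyl)-1,3-oxazolidin-2-one
Product: 19 (4R)-4-benzyl-3-{(2S)-2-[(benzyloxy)methyl]but-3-enoyl}-1,3-oxazolidin-2-one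
Conditions: TiCl4, i-Pr2NEt, CH2Cl2, 0 °C; BnOCH2Cl
Reagents that add atoms: benzyl chloromethyl ether, ClCOCc1ccccc1
Why: Evans alkylation of the chelated titanium (Z)-dienolate: the oxocarbenium-type electrophile attacks the α carbon on the face away from the 4-benzyl group, which sets C4 and leaves the alkene β,γ. The (R) auxiliary is needed for the (4S) centre of the target.

Step 11
Reactants: 19 (4R)-4-benzyl-3-{(2S)-2-[(benzyloxy)methyl]but-3-enoyl}-1,3-oxazolidin-2-one
Product: 20 (2R)-2-[(benzyloxy)methyl]but-3-en-1-ol
Conditions: LiBH4, Et2O, H2O (1 equiv), 0 °C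
Reagents that add atoms: none
Why: Reductive removal of the auxiliary is fast at 0 °C and gives a 2-vinylpropane-1,3-diol monoether whose stereocentre is no longer acidic; the auxiliary is recovered.

Step 12
Reactants: 20 (2R)-2-[(benzyloxy)methyl]but-3-en-1-ol
Product: 21 (2S)-2-[(benzyloxy)methyl]but-3-enal
Conditions: Dess–Martin periodinane, NaHCO3, CH2Cl2, 0 °C; used at once
Reagents that add atoms: none
Why: Buffered periodinane oxidation is neutral, so the α-vinyl aldehyde should form without epimerisation or alkene migration.

Step 13
Reactants: 14 1-benzyl 3-tert-butyl 2-{(3R,4R,6S)-4-[(tert-butyldimethylsilyl)oxy]-6-methyl-7-oxo-6-[(trimethylsilyl)oxy]oct-1-en-3-yl}propanedioate; 21 (2S)-2-[(benzyloxy)methyl]but-3-enal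
Product: 22 (4S,7R,8R,10S)-aldol: C1 ketone and C3 carbinol joined through C2H2; C4 carries vinyl and CH2OBn; C7 carries vinyl and CH(CO2Bn)(CO2t-Bu); C8 OSiMe2t-Bu; C10 CH3 and OSiMe3 (C3 and C11 epimers)
Conditions: LDA (2.1 equiv), THF, −78 °C; 21, −78 °C; aq NH4Cl
Reagents that add atoms: none
Why: Directed lithium aldol addition as used for 3(2H)-furanone synthesis: the first equivalent of base stores the malonate as its inert enolate and the second deprotonates C2, the only enolisable ketone position. At −78 °C the enolate should add to the aldehyde faster than it deprotonates it; the C3 configuration is lost in step 14.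

Step 14
Reactants: 22 (4S,7R,8R,10S)-aldol
Product: 23 (4S,7R,8R,10S)-C1/C3 diketone corresponding to 22 (C11 epimers)
Conditions: Dess–Martin periodinane, NaHCO3, CH2Cl2, 0 °C to rt
Reagents that add atoms: none
Why: Periodinane oxidation of a β-hydroxy ketone to the 1,3-diketone is standard and non-basic, so C4 is not exposed to enolising conditions.

Step 15
Reactants: 23 (4S,7R,8R,10S)-C1/C3 diketone
Product: 25 (4S,7R,8R,10S)-furanone diene: 3(2H)-furanone O–C3=C2–C1(=O)–C10 carrying on C3 the (2S)-1-(benzyloxy)but-3-en-2-yl group and on C10 methyl plus the chain C9H2–C8H(OSiMe2t-Bu)–C7H(CH=CH2)–C11H(CO2Bn)(CO2t-Bu), via the C10-hydroxy diketone 24 (not isolated)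
Conditions: p-TsOH·H2O (0.2 equiv), THF/H2O (20:1), rt
Reagents that add atoms: none
Why: Mild acid removes the tertiary trimethylsilyl ether, the freed C10 hydroxyl adds to the C3 carbonyl and dehydration gives the vinylogous ester (acid-mediated cyclodehydration of an α′-hydroxy 1,3-diketone). The secondary silyl ether, the tert-butyl ester and C4 should survive.

Step 16
Reactants: 25 (4S,7R,8R,10S)-furanone diene
Product: 26 (4S,7R,8R,10S)-bicyclic furanone with a (Z)-C5=C6 double bond (C15 OBn; C8 OSiMe2t-Bu; C11 benzyl tert-butyl malonate)
Conditions: second-generation Grubbs catalyst (10 mol %), 1,4-benzoquinone (10 mol %), CH2Cl2 (1 mM), 40 °C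
Reagents that add atoms: none
Why: Ring-closing metathesis of two monosubstituted alkenes; the planar furanone holds the C4 and C9 arms on one side, as in metathesis closures of other oxygen-bridged nine-membered rings. The geometry of the new alkene does not matter because step 17 removes it.

Step 17
Reactants: 26 (4S,7R,8R,10S)-bicyclic furanone with a (Z)-C5=C6 double bond
Product: 27 (4S,7R,8R,10S)-saturated bicycle with C15 OH; C8 OSiMe2t-Bu; C11 bearing CO2H and CO2t-Bu
Conditions: H2 (1 atm), Pd/C (10%), EtOAc/EtOH, rt
Reagents that add atoms: none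
Why: Heterogeneous hydrogenation saturates the disubstituted alkene and cleaves the benzyl ether and the benzyl ester in one operation; the push–pull furanone alkene is far less reactive. The acid appears while O8 is still silylated, so no 8,12-lactone can form.

Step 18
Reactants: 27 (4S,7R,8R,10S)-saturated bicycle with C15 OH and the C11 half acid
Product: 28 (4S,7R,8R,10S)-diol: C13 OH and C15 OH; C8 OSiMe2t-Bu; C12 tert-butyl ester
Conditions: BH3·THF (3 equiv), THF, −10 to 0 °C; MeOH
Reagents that add atoms: none
Why: Borane reduces a free carboxylic acid through its acyloxyborane much faster than an ester or a vinylogous ester, so only the acid should become the C13 alcohol.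

Step 19
Reactants: 28 (4S,7R,8R,10S)-diol
Product: 29 bis(2,2,2-trichloroethyl carbonate) of 28 at O13 and O15
Conditions: Cl3CCH2OCOCl (2.5 equiv), pyridine, CH2Cl2, 0 °C
Reagents that add atoms: 2,2,2-trichloroethyl chloroformate, ClC(=O)OCC(Cl)(Cl)Cl
Why: Both primary alcohols are acylated at once; on O15 the carbonate is an oxidation-resistant protecting group removable by zinc, and on O13 it is the leaving group for the later elimination.

Step 20
Reactants: 29 bis(2,2,2-trichloroethyl carbonate)
Product: 30 C8 alcohol (O13 and O15 trichloroethyl carbonates; C12 tert-butyl ester)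
Conditions: HF·pyridine, pyridine, THF, 0 °C to rt
Reagents that add atoms: none
Why: Buffered fluoride cleaves the silyl ether without touching carbonates or the furanone; the tert-butyl ester is too poor an electrophile to lactonise with the freed hydroxyl.

Step 21
Reactants: 30 C8 alcohol
Product: 31 C8 chloroacetate of 30
Conditions: (ClCH2CO)2O, pyridine, DMAP (cat.), CH2Cl2, 0 °C
Reagents that add atoms: chloroacetic anhydride, O=C(CCl)OC(=O)CCl
Why: Esterification of the hindered secondary alcohol with a reactive anhydride; the chloroacetate deactivates C8–H and can later be removed by thiourea in the presence of carbonates and the lactone.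

Step 22
Reactants: 31 C8 chloroacetate
Product: 32 (4S,7R,8R,10S)-C12 carboxylic acid with unfunctionalised C6 (C8 chloroacetate; O13 and O15 trichloroethyl carbonates)
Conditions: CF3CO2H/CH2Cl2 (1:4), 0 °C to rt
Reagents that add atoms: none
Why: Acidolysis of the tert-butyl ester (loss of the tert-butyl cation as the alkene) frees the directing acid last; chloroacetate, carbonates and furanone are acid-stable.

Step 23
Reactants: 32 (4S,7R,8R,10S)-C12 carboxylic acid with unfunctionalised C6
Product: 33 (4S,6R,7S,8R,10S)-trans-fused 6,12-lactone (C8 chloroacetate; O13 and O15 trichloroethyl carbonates)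
Conditions: Mn(OTf)2 complex of (S,S)-TIPS-pdp (3 mol %), H2O2 (2 equiv, syringe pump), (CF3)2CHOH, 0 °C
Reagents that add atoms: none
Why: The carboxylate of 32 displaces a triflate on divalent manganese, H2O2 binds, and carboxylate-assisted heterolysis of the O–O bond gives a high-valent manganese oxo carboxylate. The oxo ligand takes a hydrogen atom from C6 through a cyclic transition state made of the metal, the bound carboxylate and the C11–C7–C6 chain, and the carbon radical is captured at once by the carboxylate oxygen, so C–O replaces C–H with retention. The closest known reaction type is the manganese-catalysed, carboxylic-acid-directed γ-lactonisation of unactivated methylene groups with H2O2 in fluorinated alcohols; only the medium-ring setting is untested. The five-membered lactone closes by C–O bond formation at the γ carbon, the other four ring atoms (O, C12, C11, C7) being in place. C6 is the only new stereocentre and is fixed by which diastereotopic hydrogen is removed: with C11 on C7 and the ring torsion C5–C6–C7–C8 anti, only the hydrogen gauche to C11 can reach the oxo ligand, and its replacement gives the trans-fused (6R) ring; both ligand antipodes would be compared and the matched one used. Site selectivity between the two γ carbons is secured by the chloroacetoxy group, which deactivates C8–H. C7–H and C11–H are too close to the metal and electron-poor, and C4–H, C9–H2 and C15–H2 are deactivated by the furanone, the esters and the carbonates; C5–H2 is δ to the acid, so its abstraction needs a larger and less favoured ring transition state. No electron-rich alkene is present, and slow addition of the oxidant at 0 °C limits over-oxidation.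

Step 24
Reactants: 33 (4S,6R,7S,8R,10S)-trans-fused 6,12-lactone
Product: 34 (4S,6R,7R,8R,10S)-C8 alcohol of the lactone (O13 and O15 trichloroethyl carbonates)
Conditions: thiourea, 2,6-lutidine, EtOH/THF, 50 °C
Reagents that add atoms: none
Why: Thiourea displaces chloride and the isothiouronium nitrogen then cyclises onto the ester carbonyl, releasing the alcohol; this is specific for the chloroacetate. The weak base should leave the C13 carbonate and the lactone in place; the alcohol is taken on without delay.

Step 25
Reactants: 34 (4S,6R,7R,8R,10S)-C8 alcohol of the lactone; 35 angelic acid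
Product: 37 C8 angelate (Z)-2-methylbut-2-enoate of 34 (O13 and O15 trichloroethyl carbonates), via angelic 2,4,6-trichlorobenzoic anhydride 36 (not isolated)
Conditions: 35, 2,4,6-trichlorobenzoyl chloride, Et3N, toluene, rt; then 34, toluene, 80 °C
Reagents that add atoms: none
Why: Esterification through the Yamaguchi mixed anhydride without a nucleophilic catalyst, the conditions under which angelates form without Z to E isomerisation. If residual amine already eliminates the C13 carbonate, the product is 38 and the route converges.

Step 26
Reactants: 37 C8 angelate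
Product: 38 (4S,6R,7S,8R,10S)-11(13)-methylene lactone with O15 trichloroethyl carbonate
Conditions: DBU, CH2Cl2, 0 °C
Reagents that add atoms: none
Why: E1cB elimination: C11–H is α to the lactone carbonyl and the C13 carbonate is a good leaving group. The C15 carbonate is β only to C4–H, which is merely vinylogously acidic, so it should stay at 0 °C.

Step 27
Reactants: 38 (4S,6R,7S,8R,10S)-11(13)-methylene lactone with O15 trichloroethyl carbonate
Product: 39 the target CNP0108636.1
Conditions: Zn, AcOH/THF, rt
Reagents that add atoms: none
Why: Zinc inserts into a C–Cl bond of the trichloroethyl group and β-fragmentation releases the carbonate, which loses CO2 to give the C15 alcohol. Angelate, methylene lactone and furanone are not reduced by zinc in acetic acid at room temperature.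

## Compound list

1 | S-ethyl ethanethioate | CCSC(C)=O | starting material
2 | 1-(ethylsulfanyl)-1-[(trimethylsilyl)oxy]ethene | C=C(SCC)O[Si](C)(C)C | intermediate
3 | butane-2,3-dione | CC(=O)C(C)=O | starting material
4 | S-ethyl (3S)-3-methyl-4-oxo-3-[(trimethylsilyl)oxy]pentanethioate | CC(=O)[C@](C)(CC(=O)SCC)O[Si](C)(C)C | intermediate
5 | (3S)-3-methyl-4-oxo-3-[(trimethylsilyl)oxy]pentanal | CC(=O)[C@](C)(CC=O)O[Si](C)(C)C | intermediate
6 | 1-methoxy-4-[(prop-2-yn-1-yloxy)methyl]benzene | C#CCOCc1ccc(OC)cc1 | starting material
7 | (E)-dicyclohexyl{3-[(4-methoxybenzyl)oxy]prop-1-en-1-yl}borane | COc1ccc(COC/C=C/B(C2CCCCC2)C2CCCCC2)cc1 | intermediate (not isolated)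
8 | (E)-{3-[(4-methoxybenzyl)oxy]prop-1-en-1-yl}(methyl)zinc | COc1ccc(COC/C=C/[Zn]C)cc1 | intermediate (not isolated)
9 | (3S,5R,6E)-5-hydroxy-8-[(4-methoxybenzyl)oxy]-3-methyl-3-[(trimethylsilyl)oxy]oct-6-en-2-one | CC(=O)[C@](C)(C[C@@H](O)/C=C/COCc1ccc(OC)cc1)O[Si](C)(C)C | intermediate
10 | (3S,5R,6E)-5-[(tert-butyldimethylsilyl)oxy]-8-[(4-methoxybenzyl)oxy]-3-methyl-3-[(trimethylsilyl)oxy]oct-6-en-2-one | CC(=O)[C@](C)(C[C@@H](O[Si](C)(C)C(C)(C)C)/C=C/COCc1ccc(OC)cc1)O[Si](C)(C)C | intermediate
11 | (3S,5R,6E)-5-[(tert-butyldimethylsilyl)oxy]-8-hydroxy-3-methyl-3-[(trimethylsilyl)oxy]oct-6-en-2-one | CC(=O)[C@](C)(C[C@@H](O[Si](C)(C)C(C)(C)C)/C=C/CO)O[Si](C)(C)C | intermediate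
12 | (2E,4R,6S)-4-[(tert-butyldimethylsilyl)oxy]-6-methyl-7-oxo-6-[(trimethylsilyl)oxy]oct-2-en-1-yl methyl carbonate | CC(=O)[C@](C)(C[C@@H](O[Si](C)(C)C(C)(C)C)/C=C/COC(=O)OC)O[Si](C)(C)C | intermediate
13 | benzyl tert-butyl propanedioate | O=C(CC(=O)OC(C)(C)C)OCc1ccccc1 | starting material
14 | 1-benzyl 3-tert-butyl 2-{(3R,4R,6S)-4-[(tert-butyldimethylsilyl)oxy]-6-methyl-7-oxo-6-[(trimethylsilyl)oxy]oct-1-en-3-yl}propanedioate, both configurations at the malonate carbon | CC(=O)[C@](C)(C[C@@H](O[Si](C)(C)C(C)(C)C)[C@@H](C(C(=O)OCc1ccccc1)C(=O)OC(C)(C)C)C=C)O[Si](C)(C)C | intermediate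
15 | but-3-enoic acid | C=CCC(=O)O | starting material
16 | (4R)-4-benzyl-1,3-oxazolidin-2-one | O=C1N[C@H](Cc2ccccc2)CO1 | starting material
17 | but-3-enoic pivalic anhydride | C=CCC(=O)OC(=O)C(C)(C)C | intermediate (not isolated)
18 | (4R)-4-benzyl-3-(but-3-enoyl)-1,3-oxazolidin-2-one | C=CCC(=O)N1C(=O)OC[C@H]1Cc1ccccc1 | intermediate
19 | (4R)-4-benzyl-3-{(2S)-2-[(benzyloxy)methyl]but-3-enoyl}-1,3-oxazolidin-2-one | C=C[C@@H](COCc1ccccc1)C(=O)N1C(=O)OC[C@H]1Cc1ccccc1 | intermediate
20 | (2R)-2-[(benzyloxy)methyl]but-3-en-1-ol | C=C[C@@H](COCc1ccccc1)CO | intermediate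
21 | (2S)-2-[(benzyloxy)methyl]but-3-enal | C=C[C@@H](COCc1ccccc1)C=O | intermediate
22 | (4S,7R,8R,10S)-aldol; open chain; C1 ketone, C2H2, C3 carbinol (both configurations), C4 with vinyl and CH2OBn, C7 with vinyl and CH(CO2Bn)(CO2t-Bu), C8 OSiMe2t-Bu, C10 with CH3 and OSiMe3 | C=C[C@@H](COCc1ccccc1)C(O)CC(=O)[C@](C)(C[C@@H](O[Si](C)(C)C(C)(C)C)[C@@H](C(C(=O)OCc1ccccc1)C(=O)OC(C)(C)C)C=C)O[Si](C)(C)C | intermediate
23 | (4S,7R,8R,10S)-C1/C3 diketone corresponding to 22 | C=C[C@@H](COCc1ccccc1)C(=O)CC(=O)[C@](C)(C[C@@H](O[Si](C)(C)C(C)(C)C)[C@@H](C(C(=O)OCc1ccccc1)C(=O)OC(C)(C)C)C=C)O[Si](C)(C)C | intermediate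
24 | (4S,7R,8R,10S)-C10-hydroxy diketone (23 without the trimethylsilyl group) | C=C[C@@H](COCc1ccccc1)C(=O)CC(=O)[C@](C)(C[C@@H](O[Si](C)(C)C(C)(C)C)[C@@H](C(C(=O)OCc1ccccc1)C(=O)OC(C)(C)C)C=C)O | intermediate (not isolated)
25 | (4S,7R,8R,10S)-furanone diene; 3(2H)-furanone with the (2S)-1-(benzyloxy)but-3-en-2-yl group on C3 and, on C10, methyl and the chain C9H2–C8H(OSiMe2t-Bu)–C7H(vinyl)–C11H(CO2Bn)(CO2t-Bu) | C=C[C@@H](COCc1ccccc1)C1=CC(=O)[C@](C)(C[C@@H](O[Si](C)(C)C(C)(C)C)[C@@H](C(C(=O)OCc2ccccc2)C(=O)OC(C)(C)C)C=C)O1 | intermediate
26 | (4S,7R,8R,10S)-bicyclic furanone, (Z)-C5=C6, C15 OBn, C8 OSiMe2t-Bu, C11 benzyl tert-butyl malonate | CC(C)(C)OC(=O)C(C(=O)OCc1ccccc1)[C@H]1/C=C\[C@@H](COCc3ccccc3)C2=CC(=O)[C@](C)(C[C@H]1O[Si](C)(C)C(C)(C)C)O2 | intermediate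
27 | (4S,7R,8R,10S)-saturated bicycle, C15 OH, C8 OSiMe2t-Bu, C11 with CO2H and CO2t-Bu | CC(C)(C)OC(=O)C(C(=O)O)[C@H]1CC[C@@H](CO)C2=CC(=O)[C@](C)(C[C@H]1O[Si](C)(C)C(C)(C)C)O2 | intermediate
28 | (4S,7R,8R,10S)-diol, C13 OH and C15 OH, C8 OSiMe2t-Bu, C12 tert-butyl ester | CC(C)(C)OC(=O)C(CO)[C@H]1CC[C@@H](CO)C2=CC(=O)[C@](C)(C[C@H]1O[Si](C)(C)C(C)(C)C)O2 | intermediate
29 | (4S,7R,8R,10S)-O13,O15-bis(2,2,2-trichloroethyl carbonate), C8 OSiMe2t-Bu, C12 tert-butyl ester | CC(C)(C)OC(=O)C(COC(=O)OCC(Cl)(Cl)Cl)[C@H]1CC[C@@H](COC(=O)OCC(Cl)(Cl)Cl)C2=CC(=O)[C@](C)(C[C@H]1O[Si](C)(C)C(C)(C)C)O2 | intermediate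
30 | (4S,7R,8R,10S)-C8 alcohol, O13 and O15 trichloroethyl carbonates, C12 tert-butyl ester | CC(C)(C)OC(=O)C(COC(=O)OCC(Cl)(Cl)Cl)[C@H]1CC[C@@H](COC(=O)OCC(Cl)(Cl)Cl)C2=CC(=O)[C@](C)(C[C@H]1O)O2 | intermediate
31 | (4S,7R,8R,10S)-C8 chloroacetate, O13 and O15 trichloroethyl carbonates, C12 tert-butyl ester | CC(C)(C)OC(=O)C(COC(=O)OCC(Cl)(Cl)Cl)[C@H]1CC[C@@H](COC(=O)OCC(Cl)(Cl)Cl)C2=CC(=O)[C@](C)(C[C@H]1OC(=O)CCl)O2 | intermediate
32 | (4S,7R,8R,10S)-bicyclic furanone C12 acid with unfunctionalised C6, C8 chloroacetate, O13 and O15 trichloroethyl carbonates | OC(=O)C(COC(=O)OCC(Cl)(Cl)Cl)[C@H]1CC[C@@H](COC(=O)OCC(Cl)(Cl)Cl)C2=CC(=O)[C@](C)(C[C@H]1OC(=O)CCl)O2 | intermediate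
33 | (4S,6R,7S,8R,10S)-trans-fused 6,12-lactone, C8 chloroacetate, O13 and O15 trichloroethyl carbonates | ClC(Cl)(Cl)COC(=O)OCC1C(=O)O[C@@H]2C[C@@H](COC(=O)OCC(Cl)(Cl)Cl)C3=CC(=O)[C@](C)(C[C@@H](OC(=O)CCl)[C@@H]12)O3 | intermediate
34 | (4S,6R,7R,8R,10S)-lactone C8 alcohol, O13 and O15 trichloroethyl carbonates | ClC(Cl)(Cl)COC(=O)OCC1C(=O)O[C@@H]2C[C@@H](COC(=O)OCC(Cl)(Cl)Cl)C3=CC(=O)[C@](C)(C[C@@H](O)[C@@H]12)O3 | intermediate
35 | angelic acid, (Z)-2-methylbut-2-enoic acid | C/C=C(/C)C(=O)O | starting material
36 | angelic 2,4,6-trichlorobenzoic anhydride | C/C=C(/C)C(=O)OC(=O)c1c(Cl)cc(Cl)cc1Cl | intermediate (not isolated)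
37 | (4S,6R,7S,8R,10S)-lactone C8 angelate, O13 and O15 trichloroethyl carbonates | ClC(Cl)(Cl)COC(=O)OCC1C(=O)O[C@@H]2C[C@@H](COC(=O)OCC(Cl)(Cl)Cl)C3=CC(=O)[C@](C)(C[C@@H](OC(=O)/C(C)=C\C)[C@@H]12)O3 | intermediate
38 | (4S,6R,7S,8R,10S)-11(13)-methylene lactone C8 angelate, O15 trichloroethyl carbonate | C=C1C(=O)O[C@@H]2C[C@@H](COC(=O)OCC(Cl)(Cl)Cl)C3=CC(=O)[C@](C)(C[C@@H](OC(=O)/C(C)=C\C)[C@@H]12)O3 | intermediate
39 | CNP0108636.1, (4S,6R,7S,8R,10S) | C=C1C(=O)O[C@@H]2C[C@@H](CO)C3=CC(=O)[C@](C)(C[C@@H](OC(=O)/C(C)=C\C)[C@@H]12)O3 | target

## Step count and least certain steps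

Total: 27 steps. Longest linear sequence: 23 steps (steps 1–8 and 13–27); the branch through 15 and 16 is steps 9–12.

**Step 23 (key step).** Hydrogen abstraction may go to C5 or C8, the other C6 hydrogen may be taken and give the cis-fused lactone, a C6 hydroxyl formed without carboxylate capture may be oxidised on to the ketone, or the enol-ether side of the furanone may be attacked.
- Fallback, 32 to 33 by an amidyl-radical relay: 32 would be converted under neutral conditions (1-chloro-N,N,2-trimethylprop-1-en-1-amine, then hexamethyldisilazane and methanol) into the primary amide F1. tert-Butyl hypochlorite and iodine would give the N-iodoamide F2. Irradiation of F2 generates an amidyl radical that takes the C6 hydrogen by a 1,5-shift (C8–H is deactivated in the same way); the C6 iodide is displaced by the amide oxygen to give the iminolactone F3, and dilute aqueous acid hydrolyses F3 to 33.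

**Step 8.** The bulky C8 substituent may erode branched selectivity, the substrate stereocentre may oppose the catalyst, or the tertiary silyl ether may be lost, after which O10 attacks the allyl complex. The ligand antipode is assigned by analogy and would be checked first.
- Fallback, 11 to 14 by a sigmatropic route: 11 would be esterified with 3-tert-butoxy-3-oxopropanoic acid (carbodiimide) to the allylic malonate F4. Ireland–Claisen rearrangement of F4 (Me3SiOTf, Et3N) through a chair transition state moves the malonate carbon to C7 and leaves the vinyl group, giving the malonic half acid F5. O-Benzylation of F5 (BnBr, KHCO3) returns to 14. Control of C7 then rests on the neighbouring C8 silyloxy group.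

**Step 13.** Proton transfer from the α-vinyl aldehyde to the enolate would erase C4 and move the alkene into conjugation; retro-aldol cleavage on quenching is also possible.
- Fallback, 14 to 22 under Lewis-acid conditions: 14 would be silylated (Me3SiOTf, Et3N) to the silyl enol ether F6, and BF3·OEt2 at −78 °C would promote Mukaiyama addition of F6 to 21, giving 22 after work-up.

**Step 16.** Intermolecular metathesis may outrun ring closure, ruthenium hydrides may move the C4 vinyl group into conjugation with the furanone, or strain in the bridged ring may stop closure.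
- Fallback, 23 to 26 with the order of ring formation reversed: metathesis on the unbridged diketone 23 would give the ten-membered cyclic diketone F7 (drawn Z; either geometry serves). The acid of step 15 would then close the furanone across the ring of F7 to give 26.

**Step 18.** Borane may also reduce the C1 carbonyl or add to the enol ether of the furanone, and the malonic half acid may lose CO2 before it is reduced.
- Fallback, 27 to 28 by a nucleophilic hydride: 1,1′-carbonyldiimidazole (1 equiv) would convert 27 into the acyl imidazolide F8, which NaBH4 in aqueous THF at 0 °C reduces to 28.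

**Step 25.** The angelate may isomerise to the tiglate, slow acylation of the hindered C8 hydroxyl may give the lactone carbonyl time to migrate from O6 to O8, and the C13 carbonate may be lost early.
- Fallback, 34 to 37 by building the (Z)-alkene on the ester: 34 would be esterified with 2-[bis(2,2,2-trifluoroethoxy)phosphoryl]propanoic acid to the phosphonate ester F9. Still–Gennari olefination of F9 (KN(SiMe3)2, 18-crown-6, acetaldehyde, −78 °C) gives 37.

## Further compounds

F1 | step 23 | primary amide of 32 | NC(=O)C(COC(=O)OCC(Cl)(Cl)Cl)[C@H]1CC[C@@H](COC(=O)OCC(Cl)(Cl)Cl)C2=CC(=O)[C@](C)(C[C@H]1OC(=O)CCl)O2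
F2 | step 23 | N-iodoamide of 32 | INC(=O)C(COC(=O)OCC(Cl)(Cl)Cl)[C@H]1CC[C@@H](COC(=O)OCC(Cl)(Cl)Cl)C2=CC(=O)[C@](C)(C[C@H]1OC(=O)CCl)O2
F3 | step 23 | iminolactone corresponding to 33 | ClC(Cl)(Cl)COC(=O)OCC1C(=N)O[C@@H]2C[C@@H](COC(=O)OCC(Cl)(Cl)Cl)C3=CC(=O)[C@](C)(C[C@@H](OC(=O)CCl)[C@@H]12)O3
F4 | step 8 | tert-butyl malonate ester of allylic alcohol 11 | CC(=O)[C@](C)(C[C@@H](O[Si](C)(C)C(C)(C)C)/C=C/COC(=O)CC(=O)OC(C)(C)C)O[Si](C)(C)C
F5 | step 8 | malonic half acid with C7 set (14 without the benzyl group) | CC(=O)[C@](C)(C[C@@H](O[Si](C)(C)C(C)(C)C)[C@@H](C(C(=O)O)C(=O)OC(C)(C)C)C=C)O[Si](C)(C)C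
F6 | step 13 | trimethylsilyl enol ether of ketone 14 | C=C(O[Si](C)(C)C)[C@](C)(C[C@@H](O[Si](C)(C)C(C)(C)C)[C@@H](C(C(=O)OCc1ccccc1)C(=O)OC(C)(C)C)C=C)O[Si](C)(C)C
F7 | step 16 | ten-membered cyclic 1,3-diketone from 23 | O=C1CC(=O)[C@H](COCc2ccccc2)/C=C\[C@H](C(C(=O)OCc2ccccc2)C(=O)OC(C)(C)C)[C@H](O[Si](C)(C)C(C)(C)C)C[C@]1(C)O[Si](C)(C)C
F8 | step 18 | acyl imidazolide of 27 | CC(C)(C)OC(=O)C(C(=O)n1ccnc1)[C@H]1CC[C@@H](CO)C2=CC(=O)[C@](C)(C[C@H]1O[Si](C)(C)C(C)(C)C)O2
F9 | step 25 | C8 2-[bis(2,2,2-trifluoroethoxy)phosphoryl]propanoate of 34 | ClC(Cl)(Cl)COC(=O)OCC1C(=O)O[C@@H]2C[C@@H](COC(=O)OCC(Cl)(Cl)Cl)C3=CC(=O)[C@](C)(C[C@@H](OC(=O)C(C)P(=O)(OCC(F)(F)F)OCC(F)(F)F)[C@@H]12)O3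
A1 | alternative 1 | (E)-cyclodec-5-enone with C3 silyl and C4 set | O=C1C[C@H]([Si](C)(C)c2ccccc2)[C@H](CO[Si](c2ccccc2)(c2ccccc2)C(C)(C)C)/C=C/[C@H](CCO[Si](CC)(CC)CC)[C@H]2C[C@]1(C)OC(C)(C)O2
A2 | alternative 2 | ten-membered C6 alcohol with C4 exo-methylene | O[C@@H]1CC(=C)C2=CC(=O)[C@](C)(C[C@@H](OC(=O)/C(C)=C\C)[C@H]1C(=C)CO[Si](C)(C)C(C)(C)C)O2
A3 | alternative 3 | methylene acetal with a tetramethylpiperidinyloxy group on C8 | C=C1[C@@H](OCC)O[C@@H]2C[C@@H](CO[Si](C)(C)C(C)(C)C)C3=CC(=O)[C@](C)(C[C@@H](ON4C(C)(C)CCCC4(C)C)[C@@H]12)O3
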